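## Retrosynthetic overview

1. Numbering (germacrane): carbocycle C1–C10 with oxiranes at C1–C10 and C4–C5 and an angelate on C6; lactone C7–C11(CH3)(OAng)–C12(=O)–O–C8; C14 on C10, C15 on C4.
2. The target comes from diol 21 by oxidative lactonisation (C12–OH onto C8–OH), and 21 from cyclodecenol 19 by C8-hydroxyl-directed epoxidation of the (Z)-C1=C10 olefin.
3. 19 comes from seco-aldehyde 17 by closing the ten-membered ring at C8–C9 through an intramolecular allylboration. The enabling feature is that, in the ten-membered ring, the oxygen-bearing C8 is homoallylic to the cis-oxirane carbons (C8(O)–C9H2–C10(CH3)=C1), so a C8 aldehyde and a C1 boronate (C10=C9H2) give ring, Z-olefin and C8 carbinol in one operation.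
4. The boronate comes from allylic carbonate 14 by copper-catalysed SN2' borylation; bis-angelate 12 from ketone 10 by chelation-controlled methyl addition (C11) with double angeloylation in the flask; 10 from a syn aldol (C6, C7) of imide 6 with epoxy aldehyde 3 (C4, C5 from Sharpless epoxidation of geraniol).
5. Ring order: oxirane C4–C5, then ten-membered carbocycle, then oxirane C1–C10, then γ-lactone.

Key step: step 12

Assumption: the copper ligand in step 10 is used as the enantiomer that gives the (R)-boronate on a model (E)-2-methylalk-2-enyl carbonate; angelic anhydride and Bu3SnCH2OPMB (from Bu3SnCH2I and 4-methoxybenzyl alcohol) are taken as available reagents.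

## Route

Step 1
Reactants: 1 geraniol
Product: 2 (2S,3S)-2,3-epoxygeraniol
Conditions: Ti(OiPr)4 (cat.), L-(+)-diethyl tartrate (cat.), t-BuOOH, 4 Å MS, CH2Cl2, −20 °C
Reagents that add atoms: tert-butyl hydroperoxide, CC(C)(C)OO
Why: Sharpless asymmetric epoxidation of the allylic alcohol should set C4 and C5 (both S) by reagent control with the L-(+)-tartrate catalyst, leaving the remote olefin untouched.

Step 2
Reactants: 2 (2S,3S)-2,3-epoxygeraniol
Product: 3 (2R,3S)-2,3-epoxygeranial
Conditions: Dess–Martin periodinane, pyridine, CH2Cl2, 0 °C to rt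
Reagents that add atoms: none
Why: Dess–Martin oxidation under buffered, non-acidic conditions should give the epoxy aldehyde without opening the oxirane or touching the C5 centre.

Step 3
Reactants: 4 (S)-4-benzyl-1,3-thiazolidine-2-thione; 5 3-[(tert-butyldimethylsilyl)oxy]propanoic acid
Product: 6 N-[3-(TBS-oxy)propanoyl]-(S)-4-benzylthiazolidine-2-thione
Conditions: DCC, DMAP (cat.), CH2Cl2, 0 °C to rt
Reagents that add atoms: none
Why: Carbodiimide (Steglich-type) N-acylation of the auxiliary, which later serves as a leaving group under mild conditions.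

Step 4
Reactants: 6 N-[3-(TBS-oxy)propanoyl]-(S)-4-benzylthiazolidine-2-thione; 3 (2R,3S)-2,3-epoxygeranial
Product: 8 syn-aldol adduct (4S,5S,6S,7S), via boron enolate 7 (not isolated)
Conditions: Bu2BOTf, i-Pr2NEt, CH2Cl2, 0 °C; then 3, −78 to 0 °C; pH 7 buffer, MeOH
Reagents that add atoms: none
Why: Evans-type syn aldol of the (Z)-boron enolate through a Zimmerman–Traxler chair, in which the (S)-auxiliary sets C7 and C6 and the Cornforth preference of the epoxy aldehyde (new hydroxyl anti to the oxirane oxygen) is matched.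

Step 5
Reactants: 8 syn-aldol adduct
Product: 9 Weinreb amide (4S,5S,6S,7S)
Conditions: MeNHOMe·HCl, imidazole, CH2Cl2, rt
Reagents that add atoms: N,O-dimethylhydroxylamine hydrochloride, CNOC.Cl
Why: Aminolysis of the activated N-acyl thiazolidinethione (Weinreb amide formation) needs no Lewis acid, so the 2,3-epoxy alcohol unit should survive.

Step 6
Reactants: 9 Weinreb amide
Product: 10 (4-methoxybenzyl)oxymethyl ketone (C11 ketone)
Conditions: Bu3SnCH2OPMB, n-BuLi, THF, −78 °C; then 9, −78 to −40 °C
Reagents that add atoms: tributyl{[(4-methoxybenzyl)oxy]methyl}stannane, CCCC[Sn](CCCC)(CCCC)COCc1ccc(OC)cc1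
Why: Weinreb ketone synthesis with the α-alkoxymethyllithium from tin–lithium exchange should stop at the chelated tetrahedral intermediate and introduce C12 at the alcohol oxidation level.

Step 7
Reactants: 10 (4-methoxybenzyl)oxymethyl ketone
Product: 12 6,11-bis-angelate (11R), via magnesium dialkoxide 11 (not isolated)
Conditions: MeMgCl, THF–CH2Cl2, −78 °C; then angelic anhydride, DMAP (cat.), −78 to 0 °C
Reagents that add atoms: methylmagnesium chloride, C[Mg]Cl; angelic anhydride, C/C=C(/C)C(=O)OC(=O)/C(C)=C\C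
Why: Chelation-controlled Grignard addition, in which the C6 magnesium alkoxide chelates the C11 ketone, the C7 CH2OTBS group stands pseudo-axial (avoiding 1,3-allylic strain with C12) and methyl attacks the opposite face to set 11R; both alkoxides are then acylated in the flask.

Step 8
Reactants: 12 6,11-bis-angelate
Product: 13 (E)-allylic alcohol (C9–OH)
Conditions: SeO2 (cat.), t-BuOOH, CH2Cl2, 0 °C to rt
Reagents that add atoms: tert-butyl hydroperoxide, CC(C)(C)OO
Why: Selenium dioxide allylic oxidation (ene reaction, then 2,3-sigmatropic shift) should be selective for the (E)-methyl of the only electron-rich olefin, the angelate olefins being deactivated.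

Step 9
Reactants: 13 (E)-allylic alcohol
Product: 14 allylic methyl carbonate
Conditions: ClCO2Me, pyridine, CH2Cl2, 0 °C
Reagents that add atoms: methyl chloroformate, COC(=O)Cl
Why: Carbonate formation on the only free hydroxyl installs the leaving group for allylic substitution.

Step 10
Reactants: 14 allylic methyl carbonate
Product: 15 (1R)-allylboronate (C1–Bpin, C10=C9H2)
Conditions: CuCl (cat.), QuinoxP* (cat., whichever enantiomer delivers the (1R)-boronate), KOtBu (cat.), B2pin2, THF, 0 °C
Reagents that add atoms: bis(pinacolato)diboron, CC1(C)OB(OC1(C)C)B1OC(C)(C)C(C)(C)O1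
Why: Copper-catalysed γ-selective (SN2') allylic substitution by a boryl-copper species should place boron on C1 and move the olefin to C10=C9, the chiral ligand setting 1R; the hindered trisubstituted angelates should not undergo conjugate borylation in the aprotic medium.

Step 11
Reactants: 15 (1R)-allylboronate
Product: 16 hydroxy allylboronate (C8–OH)
Conditions: HF·pyridine, pyridine, THF, 0 °C
Reagents that add atoms: none
Why: Buffered fluoride desilylation of the primary TBS ether should leave oxirane, angelates and the pinacol boronate intact.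

Step 12
Reactants: 16 hydroxy allylboronate
Product: 19 (Z)-cyclodecenol (8R), via aldehyde 17 (not isolated), via pinacol borate 18 (not isolated)
Conditions: Dess–Martin periodinane, pyridine, CH2Cl2, 0 °C; filtrate diluted with toluene (0.002 M), 40–60 °C; aq. NaHCO3
Reagents that add atoms: none
Why: Proposed new method: oxidation unveils the C8 aldehyde, whose carbonyl binds boron so that C9, the γ-carbon of the α-substituted allyl pinacol boronate, adds through a closed six-membered chair (B, O, C8, C9, C10, C1) with transposition of the olefin to C10=C1; the closest known reactions are the bimolecular allylboration of aldehydes by α-substituted β-methallyl pinacol boronates (Z-olefin, transfer of the boron-bearing stereocentre) and tethered allylborations that close five- to eight-membered rings with the tether on the γ-carbon, whereas here the tether sits on the boron-bearing carbon and the new olefin ends up inside the ring. The carbocycle closes in a 10-exo-trig mode at C8, the six-atom chain C2–C7 spanning the 1,4-positions of the chair. The Z olefin is set by the pseudo-axial position of C2 on C1, which avoids strain with the C10 methyl and the pinacol oxygens, and is also the less strained cis-cyclodecene geometry. The 8R carbinol is set by the 1R boron-bearing centre through the same chair with C7 equatorial on C8. This reagent control is needed because Felkin–Anh attack anti to the quaternary C11 would lead to 8S. The step also needs ring closure to outrun bimolecular allylboration and loss of angelate from the β-acyloxy aldehyde, which high dilution, a neutral medium and mild heating should secure.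

Step 13
Reactants: 19 (Z)-cyclodecenol
Product: 20 1,10:4,5-diepoxy alcohol (1R,10S)
Conditions: VO(acac)2 (cat.), t-BuOOH, CH2Cl2, 0 °C
Reagents that add atoms: tert-butyl hydroperoxide, CC(C)(C)OO
Why: Vanadium-catalysed hydroxyl-directed epoxidation of the homoallylic alcohol should deliver oxygen to the face of the cis olefin that carries the C8 hydroxyl, setting 1R and 10S as a cis-oxirane.

Step 14
Reactants: 20 1,10:4,5-diepoxy alcohol
Product: 21 8,12-diol
Conditions: DDQ, CH2Cl2–pH 7 buffer, 0 °C
Reagents that add atoms: none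
Why: Oxidative cleavage of the 4-methoxybenzyl ether under buffered conditions frees the C12 hydroxyl without affecting oxiranes or angelates.

Step 15
Reactants: 21 8,12-diol
Product: 23 target lactone, via lactol 22 (not isolated)
Conditions: TEMPO (cat.), PhI(OAc)2, CH2Cl2, rt
Reagents that add atoms: none
Why: Oxoammonium (TEMPO) oxidation is selective for the primary C12 alcohol; the aldehyde closes onto the C8 hydroxyl (5-exo-trig) and the lactol is oxidised to the γ-lactone, with C6 blocked as its angelate and no stereocentre touched.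

## Compound list

1 | geraniol, (2E)-3,7-dimethylocta-2,6-dien-1-ol | CC(C)=CCC/C(C)=C/CO | starting material
2 | (2S,3S)-2,3-epoxygeraniol, [(2S,3S)-3-methyl-3-(4-methylpent-3-enyl)oxiran-2-yl]methanol | OC[C@@H]1O[C@@]1(C)CCC=C(C)C | intermediate
3 | (2R,3S)-3-methyl-3-(4-methylpent-3-enyl)oxirane-2-carbaldehyde | O=C[C@@H]1O[C@@]1(C)CCC=C(C)C | intermediate
4 | (S)-4-benzyl-1,3-thiazolidine-2-thione | S=C1SC[C@H](Cc2ccccc2)N1 | starting material
5 | 3-[(tert-butyldimethylsilyl)oxy]propanoic acid | OC(=O)CCO[Si](C)(C)C(C)(C)C | starting material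
6 | 1-[(S)-4-benzyl-2-thioxothiazolidin-3-yl]-3-(TBS-oxy)propan-1-one | S=C1SC[C@H](Cc2ccccc2)N1C(=O)CCO[Si](C)(C)C(C)(C)C | intermediate
7 | (Z)-dibutylboron enolate of 6 (not isolated) | CCCCB(CCCC)O/C(=C\CO[Si](C)(C)C(C)(C)C)N1[C@@H](Cc2ccccc2)CSC1=S | intermediate
8 | syn-aldol adduct: (2S,3S)-2-(TBS-oxymethyl)-3-hydroxy-3-[(2S,3S)-3-methyl-3-(4-methylpent-3-enyl)oxiran-2-yl]propanoyl thiazolidinethione (4S,5S,6S,7S in target numbering) | S=C1SC[C@H](Cc2ccccc2)N1C(=O)[C@@H](CO[Si](C)(C)C(C)(C)C)[C@H](O)[C@@H]1O[C@@]1(C)CCC=C(C)C | intermediate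
9 | N-methoxy-N-methyl amide of the same acid (4S,5S,6S,7S) | CON(C)C(=O)[C@@H](CO[Si](C)(C)C(C)(C)C)[C@H](O)[C@@H]1O[C@@]1(C)CCC=C(C)C | intermediate
10 | C11 ketone bearing C12H2–OPMB, free C6–OH, C8H2–OTBS (4S,5S,6S,7S) | COc1ccc(COCC(=O)[C@@H](CO[Si](C)(C)C(C)(C)C)[C@H](O)[C@@H]2O[C@@]2(C)CCC=C(C)C)cc1 | intermediate
11 | bis(chloromagnesium) 6,11-dialkoxide after methyl addition (11R; not isolated) | COc1ccc(COC[C@](C)(O[Mg]Cl)[C@@H](CO[Si](C)(C)C(C)(C)C)[C@H](O[Mg]Cl)[C@@H]2O[C@@]2(C)CCC=C(C)C)cc1 | intermediate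
12 | 6,11-bis-angelate with C12H2–OPMB, C8H2–OTBS, 4,5-oxirane, prenyl terminus (4S,5S,6S,7S,11R) | COc1ccc(COC[C@](C)(OC(=O)/C(C)=C\C)[C@@H](CO[Si](C)(C)C(C)(C)C)[C@H](OC(=O)/C(C)=C\C)[C@@H]2O[C@@]2(C)CCC=C(C)C)cc1 | intermediate
13 | (E)-allylic alcohol: as 12 with C9H2–OH on the (E)-C1=C10 olefin | COc1ccc(COC[C@](C)(OC(=O)/C(C)=C\C)[C@@H](CO[Si](C)(C)C(C)(C)C)[C@H](OC(=O)/C(C)=C\C)[C@@H]2O[C@@]2(C)CC/C=C(\C)CO)cc1 | intermediate
14 | methyl carbonate of 13 | COc1ccc(COC[C@](C)(OC(=O)/C(C)=C\C)[C@@H](CO[Si](C)(C)C(C)(C)C)[C@H](OC(=O)/C(C)=C\C)[C@@H]2O[C@@]2(C)CC/C=C(\C)COC(=O)OC)cc1 | intermediate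
15 | (1R)-allyl pinacol boronate: boron on C1, C10(CH3)=C9H2, C8H2–OTBS | COc1ccc(COC[C@](C)(OC(=O)/C(C)=C\C)[C@@H](CO[Si](C)(C)C(C)(C)C)[C@H](OC(=O)/C(C)=C\C)[C@@H]2O[C@@]2(C)CC[C@@H](B3OC(C)(C)C(C)(C)O3)C(C)=C)cc1 | intermediate
16 | as 15 with free C8H2–OH | COc1ccc(COC[C@](C)(OC(=O)/C(C)=C\C)[C@@H](CO)[C@H](OC(=O)/C(C)=C\C)[C@@H]2O[C@@]2(C)CC[C@@H](B3OC(C)(C)C(C)(C)O3)C(C)=C)cc1 | intermediate
17 | seco-aldehyde: as 16 with C8 as CHO (not isolated) | COc1ccc(COC[C@](C)(OC(=O)/C(C)=C\C)[C@@H](C=O)[C@H](OC(=O)/C(C)=C\C)[C@@H]2O[C@@]2(C)CC[C@@H](B3OC(C)(C)C(C)(C)O3)C(C)=C)cc1 | intermediate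
18 | ten-membered (Z)-cyclodecene with C8–O–Bpin (not isolated) | C/C=C(/C)C(=O)O[C@H]1[C@H]([C@H](OB2OC(C)(C)C(C)(C)O2)C/C(C)=C\CC[C@]2(C)O[C@@H]12)[C@](C)(COCc1ccc(OC)cc1)OC(=O)/C(C)=C\C | intermediate
19 | (4S,5S,6S,7S,8R,11R)-6,11-bis(angeloyloxy)-4,5-epoxy-12-(PMB-oxy)germacr-1(10)Z-en-8-ol | C/C=C(/C)C(=O)O[C@H]1[C@H]([C@H](O)C/C(C)=C\CC[C@]2(C)O[C@@H]12)[C@](C)(COCc1ccc(OC)cc1)OC(=O)/C(C)=C\C | intermediate
20 | (1R,4S,5S,6S,7S,8R,10S,11R)-1,10:4,5-diepoxy analogue of 19 | C/C=C(/C)C(=O)O[C@H]1[C@H]([C@H](O)C[C@]2(C)O[C@@H]2CC[C@]2(C)O[C@@H]12)[C@](C)(COCc1ccc(OC)cc1)OC(=O)/C(C)=C\C | intermediate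
21 | 8,12-diol (PMB removed) | C/C=C(/C)C(=O)O[C@H]1[C@H]([C@H](O)C[C@]2(C)O[C@@H]2CC[C@]2(C)O[C@@H]12)[C@](C)(CO)OC(=O)/C(C)=C\C | intermediate
22 | 12,8-lactol (C12 hemiacetal, either configuration; not isolated) | C/C=C(/C)C(=O)O[C@H]1[C@@H]2[C@@H](C[C@]3(C)O[C@@H]3CC[C@]3(C)O[C@@H]13)OC(O)[C@]2(C)OC(=O)/C(C)=C\C | intermediate
23 | (1R,4S,5S,6S,7S,8R,10S,11R)-6,11-bis(angeloyloxy)-1,10:4,5-diepoxygermacran-12,8-olide (CNP0219924.1) | C/C=C(/C)C(=O)O[C@H]1[C@@H]2[C@@H](C[C@]3(C)O[C@@H]3CC[C@]3(C)O[C@@H]13)OC(=O)[C@]2(C)OC(=O)/C(C)=C\C | target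

## Step count and risks

Total steps: 15. Longest linear sequence: 14 (steps 1, 2 and 4–15, from geraniol).

**Step 12 (labelled Proposed new method).** The ring closure may lose to bimolecular allylboration (oligomers), may pass through the chair with C2 equatorial or a boat (E-olefin or the C8 epimer), or the β-acyloxy aldehyde may lose angelate by elimination before it cyclises. Fallback with known chemistry, from 13 back to 19: 13 is converted into the (E)-allylic chloride F1 (MsCl, LiCl, 2,4,6-collidine, DMF, 0 °C), desilylated to the primary alcohol F2 (HF·pyridine) and oxidised to the chloro aldehyde F3 (Dess–Martin periodinane). SmI2 in THF–HMPA at high dilution then closes the same C8–C9 bond by a Barbier-type coupling, known for medium rings, which joins the primary allylic carbon to the aldehyde with retention of olefin geometry; it should give the (E)-cyclodecenol F4 after separation of C8 epimers. Thiyl-radical isomerisation (PhSSPh cat., hν, benzene), known to relax strained trans olefins in medium rings to the cis isomers, should then give 19; irradiation is kept short to spare the angelates.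

**Step 10.** The boryl-copper species may add to the angelates, substitute without allylic transposition, or give poor facial control at C1 on this (E)-2-methyl-substituted carbonate. Fallback, from 13 back to 15: Mitsunobu etherification of 13 with 4-nitrophenol (PPh3, DIAD) gives the allylic aryl ether F5, which is borylated with B2pin2 under a chiral six-membered N-heterocyclic-carbene CuCl catalyst with NaOtBu and MeOH. This substrate and catalyst class is stereoconvergent with respect to olefin geometry and does not depend on a carbonate leaving group.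

**Step 7.** Acylation of the hindered tertiary magnesium alkoxide may stall, that alkoxide may attack the neighbouring oxirane at C5, or chelation control at C11 may erode. Fallback, from 9 back to 12: MeMgCl converts 9 into the methyl ketone F6, and angelic anhydride with DMAP acylates the C6 hydroxyl to give the keto angelate F7. The (4-methoxybenzyl)oxymethyl unit is then added as its organocerium reagent (Bu3SnCH2OPMB, n-BuLi, CeCl3, THF, −78 °C) under Felkin–Anh control, anti to C6, which should lead to the same 11R centre without chelation; the more nucleophilic tertiary alkoxide is acylated in the flask with angelic anhydride to give 12.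

## Further compounds

F1 | step 12 | (E)-allylic chloride: 13 with C9H2–Cl in place of C9H2–OH | COc1ccc(COC[C@](C)(OC(=O)/C(C)=C\C)[C@@H](CO[Si](C)(C)C(C)(C)C)[C@H](OC(=O)/C(C)=C\C)[C@@H]2O[C@@]2(C)CC/C=C(\C)CCl)cc1
F2 | step 12 | primary alcohol: F1 with free C8H2–OH | COc1ccc(COC[C@](C)(OC(=O)/C(C)=C\C)[C@@H](CO)[C@H](OC(=O)/C(C)=C\C)[C@@H]2O[C@@]2(C)CC/C=C(\C)CCl)cc1
F3 | step 12 | chloro aldehyde: F2 with C8 as CHO | COc1ccc(COC[C@](C)(OC(=O)/C(C)=C\C)[C@@H](C=O)[C@H](OC(=O)/C(C)=C\C)[C@@H]2O[C@@]2(C)CC/C=C(\C)CCl)cc1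
F4 | step 12 | (E)-cyclodecenol: 1(10)E isomer of 19 | C/C=C(/C)C(=O)O[C@H]1[C@H]([C@H](O)C/C(C)=C/CC[C@]2(C)O[C@@H]12)[C@](C)(COCc1ccc(OC)cc1)OC(=O)/C(C)=C\C
F5 | step 10 | allylic 4-nitrophenyl ether of 13 | COc1ccc(COC[C@](C)(OC(=O)/C(C)=C\C)[C@@H](CO[Si](C)(C)C(C)(C)C)[C@H](OC(=O)/C(C)=C\C)[C@@H]2O[C@@]2(C)CC/C=C(\C)COc3ccc(cc3)[N+](=O)[O-])cc1
F6 | step 7 | methyl ketone (C11 acetyl) with free C6–OH | CC(=O)[C@@H](CO[Si](C)(C)C(C)(C)C)[C@H](O)[C@@H]1O[C@@]1(C)CCC=C(C)C
F7 | step 7 | methyl ketone C6-angelate | CC(=O)[C@@H](CO[Si](C)(C)C(C)(C)C)[C@H](OC(=O)/C(C)=C\C)[C@@H]1O[C@@]1(C)CCC=C(C)C
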